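Early times came first for me: in the noon and spring runs a single-handed free catalyst turned a racemic pair of substrates into two products at −20 °C, and I wanted to know how the new flasks would divide their reagent between those products.

all flasks: free catalyst 0.80 mM

|  | left-handed substrate | right-handed substrate | reagent | temperature | remark | time |
|---|---|---|---|---|---|---|
| noon | 0.40 M | 0.40 M | 0.32 M | −20 °C | run made earlier |  |
| spring | 0.60 M | 0.60 M | 0.32 M | −20 °C | run made earlier |  |
| Friday's | 0.40 M | 0.40 M | 0.320 M |  | everything together at the start at −50 °C, warmed to −20 °C at 5.0 h | 12 h |
| Wednesday's | 0.40 M | 0.40 M | 0.320 M (fed, over 5.0 h) | −20 °C | all else is in the flask from the start; the feed brings no volume worth counting | 12 h |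
| Tuesday's | 0.40 M | 0.40 M | 0.320 M (fed, over 5.0 h) |  | the addition at −50 °C, then warmed to −20 °C; the feed brings no volume worth counting | 12 h |
| Sunday's | 0.40 M | 0.40 M | 0.320 M | −20 °C | everything together at the start | 12 h |

- free catalyst is single-handed; left-handed substrate and right-handed substrate are mirror images of each other, charged as a racemate, each of them at the stated concentration
- what was read earlier has a scatter of 1.5 percentage points, one standard deviation
- on the list of suspects stand: free catalyst + left-handed substrate <-> catalyst intermediate A; free catalyst + right-handed substrate <-> catalyst intermediate B; reagent + catalyst intermediate A -> free catalyst + left-handed product; reagent + catalyst intermediate B -> free catalyst + right-handed product; 2 free catalyst <-> resting dimer; free catalyst <-> dormant form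
- the earlier runs do not show what temperature does; that part of a forecast is a guess

| run | time / h | right-handed product / % | left-handed product / % | left-handed substrate / % |
|---|---|---|---|---|
| noon | 0.833 | 6 | 20 | 32 |
| noon | 2.50 | 11 | 26 | 22 |
| noon | 5.00 | 10 | 32 | 23 |
| noon | 8.00 | 9 | 28 | 20 |
| spring | 0.333 | 3 | 9 | 42 |
| spring | 0.833 | 2 | 16 | 38 |
| spring | 1.50 | 4 | 17 | 32 |
| spring | 2.50 | 6 | 22 | 32 |

(each reading ± 1.5 percentage points)

* the flask with the highest amount of right-handed product, in percent of the left-handed substrate and right-handed substrate together charged ("all alike" if they lie within 1.5 percentage points) (Friday's / Wednesday's / Tuesday's / Sunday's / all alike)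
* final right-handed product, as a percentage of the left-handed substrate and right-handed substrate together charged, in Friday's
* final right-handed product, as a percentage of the left-handed substrate and right-handed substrate together charged, in Wednesday's
* final right-handed product, as a percentage of the left-handed substrate and right-handed substrate together charged, in Tuesday's
* final right-handed product, as a percentage of the left-handed substrate and right-handed substrate together charged, in Sunday's

At 0.833 h the noon run read 6% right-handed product and 20% left-handed product, so 23.1% of what had formed was right-handed. Each suspected product step spends one reagent, so both products together have a ceiling: the reagent charge over both substrates, 40.0% for the noon recipe and the four flasks, and 26.7% for spring. The readings stand there: the last 3 noon readings average 38.7%, and the last spring reading totals 28.0%. So I took reagent as the limiting reagent, read the large total from the ceiling, and reckoned the small right-handed part as a correction to it: 9.24%.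

The weak link was the share, which rested on 6% read with a scatter of 1.5 percentage points. Pooling those last 3 noon readings gave 25.9% as the right-handed share, right-handed product over both products, and that made 10.3%. The early and pooled shares lay close, so I kept the pooled one for the fed Wednesday's. The runs show nothing of temperature, so using it for Friday's and Tuesday's at −50 °C was a guess, and my own figure for all four flasks was 10.3%.

The forecast, whose numbers differ from my figure, gave 9.5% for Friday's, 10% for Wednesday's, 9.3% for Tuesday's and 10% for Sunday's, “so they should be alike”, with the verdict all alike.

Friday's flask held the most right-handed product, 18.1%, followed by Tuesday's 14.5%, Sunday's 10.3% and Wednesday's 9.64%.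

    free catalyst + left-handed substrate ⇌ catalyst intermediate A (K = 2.60 M⁻¹, k = 1.70 M⁻¹ s⁻¹, Ea = 46.0 kJ mol⁻¹, ΔH = 28.0 kJ mol⁻¹)
    free catalyst + right-handed substrate ⇌ catalyst intermediate B (K = 1.40 M⁻¹, k = 3.10 M⁻¹ s⁻¹, Ea = 50.0 kJ mol⁻¹, ΔH = −76.0 kJ mol⁻¹)
    reagent + catalyst intermediate A → free catalyst + left-handed product (k = 1.10 M⁻¹ s⁻¹, Ea = 48.0 kJ mol⁻¹)
    reagent + catalyst intermediate B → free catalyst + right-handed product (k = 0.440 M⁻¹ s⁻¹, Ea = 39.0 kJ mol⁻¹)
    2 free catalyst ⇌ resting dimer (K = 440 M⁻¹, k = 0.0460 M⁻¹ s⁻¹, Ea = 45.0 kJ mol⁻¹, ΔH = −21.0 kJ mol⁻¹)
    free catalyst ⇌ dormant form (K = 2.90, k = 1.50 × 10⁻⁵ s⁻¹, Ea = 80.0 kJ mol⁻¹, ΔH = −60.0 kJ mol⁻¹)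
    (constants at −20 °C)

Friday's stood with everything together at −50 °C for 5.0 h before warming to −20 °C; at 12.0 h its reagent was down to 0.055% of its charge, both products totalled 40.0%, and the right-handed share was 45.2%. Wednesday's, fed over 5.0 h at −20 °C, had half of its left-handed product step behind it by 3.22 h and ended at a share of 24.1%. The repeat of Wednesday's at −35 °C ended with 5.47% of its reagent left and a right-handed share of 79.2%.

The runs stem from a simulated flask for an exercise; the scatter is artificial.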